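A direct plan would close the 1,2-dioxane early, by letting a ketal hydroperoxide open an oxetane, and would decorate the ring afterwards. The 6-methoxy-1,2-dioxane ester A1 would be allylated at C6 through its peroxycarbenium ion to give the 6-allyl-1,2-dioxane ester A2, and the enone chain would then be grown on the ring through aldehyde A3. Its weakest steps would be:
- the allylation that creates the quaternary carbon C6, because its configuration would rest only on a facial preference of a half-chair cation that must tell CH3 from CH2R across the ring;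
- the addition of an alkenyllithium or alkenylcerium reagent to A3, because a basic, reducing organometallic would meet the O–O bond, the ester and the acidic C2–H on the most valuable material;
- the shuttling of oxidation levels (C1 made as an alcohol and oxidised twice; hydroboration, oxidation, addition, oxidation and desilylation to turn an allyl group into the enone), many steps for little complexity.

Plan of the new route. The feature used is that O2 on ring carbon C3 stands 1,3 to the carboxyl carbon C1, so the β-peroxy ester is an opened 3-methyloxetan-2-one. The O1–O2 bridge from C6 reaches C3 through C4–C5, so a C6 hydroperoxide sits ready for 6-exo-tet attack on the lactone β-carbon.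
Bonds cut: O2–C3 (hydroperoxide opens the β-lactone, inversion); C2–C3 and C1–O (acyl halide–aldehyde cyclocondensation); C4–C5 (Wittig); C6–O1 (invertive perhydrolysis of a glycidol-derived 2,2-disubstituted epoxide); C9–C10 (alkenyllithium); C7–C8 (cuprate).
Ring order: the whole carbon chain and all three stereocentres exist before any ring of the target. Only an oxirane and then the oxetan-2-one are carried, and the 1,2-dioxane forms last, in step 15, followed by one oxidation.
The weak steps do not occur: C6 is fixed by Sharpless epoxidation and a stereospecific inversion, C3 by a catalyst-controlled lactone and a second inversion. Both organometallic steps precede the first O–O bond, and C1 arrives at the acid level.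

Key step: step 15

Remark on numbering: C1–C14 are the atoms of the acid chain of the target (C1 ester carbon, C3 and C6 ring carbons, C9 ketone carbon, C14 carbinol carbon).
Assumption: O-trimethylsilylquinidine is taken as the pseudoenantiomer that gives the (3S,4R)-lactone from propanoyl chloride and an aliphatic aldehyde; if the sense is the opposite, O-trimethylsilylquinine is used and nothing else changes.
Remark: compounds 14–19, 21–23 and 26–29 are mixtures of two epimers at the side-chain carbinol carbon (C9), which becomes the ketone in step 16.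

Step 1
Reactants: 1 2-methylprop-2-en-1-ol
Product: 3 [(2R)-2-methyloxiran-2-yl]methyl 4-methylbenzenesulfonate, via (S)-2-methylglycidol 2 (not isolated)
Conditions: Ti(OiPr)4 (5 mol %), L-(+)-diisopropyl tartrate (6 mol %), cumene hydroperoxide, 4 Å molecular sieves, CH2Cl2, −20 °C; P(OMe)3; TsCl, Et3N, DMAP (cat.), −10 °C
Reagents that add atoms: cumene hydroperoxide CC(C)(OO)c1ccccc1; 4-methylbenzenesulfonyl chloride Cc1ccc(cc1)S(=O)(=O)Cl
Why: Sharpless asymmetric epoxidation with in situ sulfonylation, in which the Ti(OiPr)4–L-(+)-diisopropyl tartrate catalyst delivers oxygen to one face of the 1,1-disubstituted allylic alcohol and so sets the quaternary carbon (future C6) as (S)-2, the label becoming R in tosylate 3 only through the change in CIP priorities.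

Step 2
Reactants: 3 [(2R)-2-methyloxiran-2-yl]methyl 4-methylbenzenesulfonate; 4 allylmagnesium bromide
Product: 6 (2R)-2-(but-3-en-1-yl)-2-methyloxirane, via tosyloxy alkoxide 5 (not isolated)
Conditions: 4 (1.3 equiv), CuI (10 mol %), THF, −40 → −10 °C; then NaOH (2 M aq.), 0 °C → rt
Reagents that add atoms: none
Why: CuI-catalysed Grignard opening of the epoxide at its CH2 carbon (future C7), which is much faster than direct displacement of the neopentyl-type tosylate, followed by intramolecular Williamson closure of the tertiary alkoxide onto the tosylate (3-exo-tet), in which no bond to the quaternary carbon is broken and the former CH2OTs carbon becomes the new epoxide CH2 (future C5).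

Step 3
Reactants: 6 (2R)-2-(but-3-en-1-yl)-2-methyloxirane
Product: 8 3-[(2R)-2-methyloxiran-2-yl]propanal, via ozonide 7 (not isolated)
Conditions: O3, CH2Cl2, −78 °C; PPh3, −78 °C → rt
Reagents that add atoms: ozone [O-][O+]=O
Why: ozonolysis with reductive work-up, which cleaves the only alkene to the aldehyde (future C9) and leaves the epoxide untouched.

Step 4
Reactants: 9 6-methylhept-5-en-2-one
Product: 10 6-hydroxy-6-methylheptan-2-one
Conditions: H2SO4 (35% aq.), 0 °C → rt
Reagents that add atoms: water O
Why: acid-catalysed Markovnikov hydration of the trisubstituted alkene through the tertiary cation, which gives the tertiary alcohol (future C14) and leaves the ketone alone.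

Step 5
Reactants: 10 6-hydroxy-6-methylheptan-2-one
Product: 11 6-methyl-6-[(triethylsilyl)oxy]heptan-2-one
Conditions: TESOTf (1.2 equiv), 2,6-lutidine (2 equiv), CH2Cl2, −78 °C
Reagents that add atoms: triethylsilyl trifluoromethanesulfonate CC[Si](CC)(CC)OS(=O)(=O)C(F)(F)F
Why: silylation of the hindered tertiary alcohol with a silyl triflate and a weak hindered base at −78 °C, where enol silane formation from the methyl ketone is slow.

Step 6
Reactants: 11 6-methyl-6-[(triethylsilyl)oxy]heptan-2-one
Product: 12 N'-{6-methyl-6-[(triethylsilyl)oxy]heptan-2-ylidene}-2,4,6-tri(propan-2-yl)benzenesulfonohydrazide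
Conditions: 2,4,6-tri(propan-2-yl)benzenesulfonohydrazide (1.05 equiv), THF, MgSO4, rt
Reagents that add atoms: 2,4,6-tri(propan-2-yl)benzenesulfonohydrazide CC(C)c1cc(C(C)C)c(S(=O)(=O)NN)c(C(C)C)c1
Why: condensation of the methyl ketone to the arenesulfonylhydrazone, whose sulfonamide nitrogen lies syn to the methyl group as the Shapiro reaction requires.

Step 7
Reactants: 12 N'-{6-methyl-6-[(triethylsilyl)oxy]heptan-2-ylidene}-2,4,6-tri(propan-2-yl)benzenesulfonohydrazide; 8 3-[(2R)-2-methyloxiran-2-yl]propanal
Product: 15 tert-butyl(dimethyl)({8-methyl-4-methylidene-1-[(2R)-2-methyloxiran-2-yl]-8-[(triethylsilyl)oxy]nonan-3-yl}oxy)silane (both epimers at C3), via alkenyllithium 13 (not isolated), via epoxy alcohol 14 (not isolated)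
Conditions: 12 (1.15 equiv), n-BuLi (2.3 equiv), THF, −78 → 0 °C; 8, −78 °C; aq. NH4Cl; crude alcohol: TBSCl, imidazole, DMF, 0 °C → rt
Reagents that add atoms: tert-butyl(chloro)dimethylsilane CC(C)(C)[Si](C)(C)Cl
Why: Shapiro reaction, in which double deprotonation at the methyl group and loss of sulfinate and dinitrogen give the 2-lithio-1-alkene 13, whose 1,2-addition to the aldehyde at −78 °C forms the C9–C10 bond much faster than it attacks the 2,2-disubstituted epoxide, and the crude alcohol is silylated at once so that the free hydroxyl cannot open the neighbouring epoxide.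

Step 8
Reactants: 15 tert-butyl(dimethyl)({8-methyl-4-methylidene-1-[(2R)-2-methyloxiran-2-yl]-8-[(triethylsilyl)oxy]nonan-3-yl}oxy)silane
Product: 16 (2S)-5-[(tert-butyldimethylsilyl)oxy]-2-hydroperoxy-2,10-dimethyl-6-methylidene-10-[(triethylsilyl)oxy]undecan-1-ol
Conditions: H2O2 (anhydrous, ca. 10 equiv in Et2O), H3PMo12O40 (2 mol %), Et2O, 0 °C
Reagents that add atoms: hydrogen peroxide OO
Why: acid-catalysed perhydrolysis of a 2,2-disubstituted epoxide, in which hydrogen peroxide in large excess attacks the tertiary carbon of the activated oxirane from the rear (borderline SN2), so that C6 receives the O–O unit with inversion (2S here) and the former epoxide CH2 becomes the primary alcohol.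

Step 9
Reactants: 16 (2S)-5-[(tert-butyldimethylsilyl)oxy]-2-hydroperoxy-2,10-dimethyl-6-methylidene-10-[(triethylsilyl)oxy]undecan-1-ol
Product: 17 triethyl({(2S)-5-[(tert-butyldimethylsilyl)oxy]-2,10-dimethyl-6-methylidene-10-[(triethylsilyl)oxy]-2-[(triethylsilyl)peroxy]undecyl}oxy)silane
Conditions: TESCl (2.4 equiv), imidazole (4 equiv), DMF, 0 °C
Reagents that add atoms: chlorotriethylsilane CC[Si](CC)(CC)Cl
Why: silylation of both the hydroperoxide and the primary alcohol, which avoids any need to tell them apart and gives a tertiary triethylsilyl peroxide, a protecting group that should withstand chromatography, ylides and weak acids and fall to fluoride.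

Step 10
Reactants: 17 triethyl({(2S)-5-[(tert-butyldimethylsilyl)oxy]-2,10-dimethyl-6-methylidene-10-[(triethylsilyl)oxy]-2-[(triethylsilyl)peroxy]undecyl}oxy)silane
Product: 19 (2S)-5-[(tert-butyldimethylsilyl)oxy]-2,10-dimethyl-6-methylidene-10-[(triethylsilyl)oxy]-2-[(triethylsilyl)peroxy]undecanal, via alkoxysulfonium salt 18 (not isolated)
Conditions: (COCl)2 (2 equiv), DMSO (4 equiv), CH2Cl2, −78 → −40 °C; Et3N (6 equiv), −78 → 0 °C
Reagents that add atoms: none
Why: Swern oxidation applied directly to a primary triethylsilyl ether, in which chlorodimethylsulfonium exchanges only the primary Si–O bond to give 18 and then the aldehyde, while the tertiary silyl peroxide and the secondary and tertiary silyl ethers stay, and the aldehyde has no α-hydrogen so C6 cannot epimerise.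

Step 11
Reactants: 19 (2S)-5-[(tert-butyldimethylsilyl)oxy]-2,10-dimethyl-6-methylidene-10-[(triethylsilyl)oxy]-2-[(triethylsilyl)peroxy]undecanal; 20 (triphenyl-λ5-phosphanylidene)acetaldehyde
Product: 21 (2E,4S)-7-[(tert-butyldimethylsilyl)oxy]-4,12-dimethyl-8-methylidene-12-[(triethylsilyl)oxy]-4-[(triethylsilyl)peroxy]tridec-2-enal
Conditions: 20 (1.3 equiv), toluene, 70 °C
Reagents that add atoms: none
Why: Wittig reaction with a formyl-stabilised ylide, which adds C4 and C3 as the (E)-enal under neutral conditions, the quaternary carbon next to the new alkene slowing a second olefination.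

Step 12
Reactants: 21 (2E,4S)-7-[(tert-butyldimethylsilyl)oxy]-4,12-dimethyl-8-methylidene-12-[(triethylsilyl)oxy]-4-[(triethylsilyl)peroxy]tridec-2-enal
Product: 23 (4S)-7-[(tert-butyldimethylsilyl)oxy]-4,12-dimethyl-8-methylidene-12-[(triethylsilyl)oxy]-4-[(triethylsilyl)peroxy]tridecanal, via iminium ion 22 (not isolated)
Conditions: diethyl 2,6-dimethyl-1,4-dihydropyridine-3,5-dicarboxylate (1.2 equiv), dibenzylammonium trifluoroacetate (10 mol %), THF, rt
Reagents that add atoms: none
Why: organocatalytic transfer hydrogenation, in which the secondary ammonium salt activates only the enal as iminium ion 22 and the Hantzsch ester delivers hydride to C5, so that the unactivated 1,1-disubstituted alkene and the O–O bond, which diimide or metal hydrides would not spare, are left alone.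

Step 13
Reactants: 23 (4S)-7-[(tert-butyldimethylsilyl)oxy]-4,12-dimethyl-8-methylidene-12-[(triethylsilyl)oxy]-4-[(triethylsilyl)peroxy]tridecanal; 24 propanoyl chloride
Product: 26 (3S,4R)-4-[(3R)-6-[(tert-butyldimethylsilyl)oxy]-3,11-dimethyl-7-methylidene-11-[(triethylsilyl)oxy]-3-[(triethylsilyl)peroxy]dodecyl]-3-methyloxetan-2-one, via methylketene 25 (not isolated)
Conditions: 24 (2 equiv), iPr2NEt (2.5 equiv), O-trimethylsilylquinidine (10 mol %), LiClO4 (2 equiv), CH2Cl2/Et2O, −78 °C
Reagents that add atoms: none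
Why: cinchona alkaloid/LiClO4-catalysed acyl halide–aldehyde cyclocondensation, in which the alkaloid turns methylketene 25 into a chiral (Z)-ammonium enolate that adds to the lithium-activated aldehyde through a closed transition state and lactonises, setting C2 (S) and C3 (R in the lactone) together as the cis-oxetan-2-one under catalyst control, independent of the remote C6 (whose label reads R here only through CIP priorities).

Step 14
Reactants: 26 (3S,4R)-4-[(3R)-6-[(tert-butyldimethylsilyl)oxy]-3,11-dimethyl-7-methylidene-11-[(triethylsilyl)oxy]-3-[(triethylsilyl)peroxy]dodecyl]-3-methyloxetan-2-one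
Product: 27 (3S,4R)-4-[(3S)-3-hydroperoxy-6,11-dihydroxy-3,11-dimethyl-7-methylidenedodecyl]-3-methyloxetan-2-one
Conditions: HF·pyridine, pyridine, THF, 0 °C → rt
Reagents that add atoms: none
Why: fluoride-mediated Si–O cleavage under buffered acidic conditions that a β-lactone tolerates, which frees the hydroperoxide and both alcohols, and any ring closure that already occurs here gives the acid that step 15 would form anyway.

Step 15
Reactants: 27 (3S,4R)-4-[(3S)-3-hydroperoxy-6,11-dihydroxy-3,11-dimethyl-7-methylidenedodecyl]-3-methyloxetan-2-one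
Product: 29 methyl (2S)-2-[(3S,6S)-6-(3,8-dihydroxy-8-methyl-4-methylidenenonyl)-6-methyl-1,2-dioxan-3-yl]propanoate, via cesium carboxylate 28 (not isolated)
Conditions: Cs2CO3 (1.5 equiv), DMF (0.005 M), 0 °C → rt; then MeI (3 equiv), 0 °C
Reagents that add atoms: iodomethane CI
Why: Proposed new method: the cesium salt of the tertiary hydroperoxide (far more acidic than the two alcohols) attacks the β-carbon C3 of the oxetan-2-one from the side opposite to the ring oxygen, the alkyl C–O bond breaks with release of the four-ring strain, and the carboxylate 28 set free is methylated in the same flask. The closest known reaction types are the SN2 opening of β-lactones at the β-carbon by soft anions (azide, thiolates, sulfonamide anions), which goes with inversion, and the base-mediated 6-exo-tet displacement of secondary sulfonates by hydroperoxides used to make 1,2-dioxanes. The 1,2-dioxane (O1, O2, C3, C4, C5, C6) closes in the 6-exo-tet mode. C3 is the only stereocentre affected and is inverted from R in the lactone to S, so its configuration follows from the catalyst-controlled lactone and not from a facial preference, while C2 and C6 are untouched. The step needs attack at the alkyl and not the acyl carbon, which the tether secures because acyl attack would require an eight-membered perester and high dilution suppresses intermolecular acyl transfer; base-induced loss of the peroxide is held back because the ring-closed product is a carboxylate until the cold methylation.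

Step 16
Reactants: 29 methyl (2S)-2-[(3S,6S)-6-(3,8-dihydroxy-8-methyl-4-methylidenenonyl)-6-methyl-1,2-dioxan-3-yl]propanoate
Product: 30 aikupikoxide D
Conditions: Dess–Martin periodinane (1.5 equiv), NaHCO3, CH2Cl2, 0 °C → rt
Reagents that add atoms: none
Why: Dess–Martin oxidation of the secondary allylic alcohol under bicarbonate buffering, which gives the α-methylene ketone, removes the stereo-irrelevant carbinol centre and leaves the tertiary alcohol, the dialkyl peroxide and the β-peroxy ester untouched (C6 reads R in 30 only through CIP priorities).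

**Compound list**

1 | 2-methylprop-2-en-1-ol | C=C(C)CO | starting material
2 | [(2S)-2-methyloxiran-2-yl]methanol, (S)-2-methylglycidol | C[C@]1(CO)CO1 | intermediate (not isolated)
3 | [(2R)-2-methyloxiran-2-yl]methyl 4-methylbenzenesulfonate | C[C@]1(COS(=O)(=O)c2ccc(C)cc2)CO1 | intermediate
4 | allylmagnesium bromide | C=CC[Mg]Br | starting material
5 | (2R)-2-hydroxy-2-methylhex-5-en-1-yl 4-methylbenzenesulfonate (present as its magnesium alkoxide) | C[C@](O)(COS(=O)(=O)c1ccc(C)cc1)CCC=C | intermediate (not isolated)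
6 | (2R)-2-(but-3-en-1-yl)-2-methyloxirane | C[C@]1(CO1)CCC=C | intermediate
7 | 3-{2-[(2R)-2-methyloxiran-2-yl]ethyl}-1,2,4-trioxolane | C[C@]1(CO1)CCC1OCOO1 | intermediate (not isolated)
8 | 3-[(2R)-2-methyloxiran-2-yl]propanal | C[C@]1(CO1)CCC=O | intermediate
9 | 6-methylhept-5-en-2-one | CC(=O)CCC=C(C)C | starting material
10 | 6-hydroxy-6-methylheptan-2-one | CC(=O)CCCC(C)(C)O | intermediate
11 | 6-methyl-6-[(triethylsilyl)oxy]heptan-2-one | CC(=O)CCCC(C)(C)O[Si](CC)(CC)CC | intermediate
12 | N'-{6-methyl-6-[(triethylsilyl)oxy]heptan-2-ylidene}-2,4,6-tri(propan-2-yl)benzenesulfonohydrazide | CC(CCCC(C)(C)O[Si](CC)(CC)CC)=NNS(=O)(=O)c1c(C(C)C)cc(C(C)C)cc1C(C)C | intermediate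
13 | {6-methyl-6-[(triethylsilyl)oxy]hept-1-en-2-yl}lithium | [Li]C(=C)CCCC(C)(C)O[Si](CC)(CC)CC | intermediate (not isolated)
14 | 8-methyl-4-methylidene-1-[(2R)-2-methyloxiran-2-yl]-8-[(triethylsilyl)oxy]nonan-3-ol, both epimers at C3 | C[C@]1(CO1)CCC(O)C(=C)CCCC(C)(C)O[Si](CC)(CC)CC | intermediate (not isolated)
15 | tert-butyl(dimethyl)({8-methyl-4-methylidene-1-[(2R)-2-methyloxiran-2-yl]-8-[(triethylsilyl)oxy]nonan-3-yl}oxy)silane, both epimers at C3 | C[C@]1(CO1)CCC(O[Si](C)(C)C(C)(C)C)C(=C)CCCC(C)(C)O[Si](CC)(CC)CC | intermediate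
16 | (2S)-5-[(tert-butyldimethylsilyl)oxy]-2-hydroperoxy-2,10-dimethyl-6-methylidene-10-[(triethylsilyl)oxy]undecan-1-ol | C[C@@](OO)(CO)CCC(O[Si](C)(C)C(C)(C)C)C(=C)CCCC(C)(C)O[Si](CC)(CC)CC | intermediate
17 | triethyl({(2S)-5-[(tert-butyldimethylsilyl)oxy]-2,10-dimethyl-6-methylidene-10-[(triethylsilyl)oxy]-2-[(triethylsilyl)peroxy]undecyl}oxy)silane | C[C@@](OO[Si](CC)(CC)CC)(CO[Si](CC)(CC)CC)CCC(O[Si](C)(C)C(C)(C)C)C(=C)CCCC(C)(C)O[Si](CC)(CC)CC | intermediate
18 | {[(2S)-5-[(tert-butyldimethylsilyl)oxy]-2,10-dimethyl-6-methylidene-10-[(triethylsilyl)oxy]-2-[(triethylsilyl)peroxy]undecyl]oxy}(dimethyl)sulfonium chloride | C[S+](C)OC[C@@](C)(OO[Si](CC)(CC)CC)CCC(O[Si](C)(C)C(C)(C)C)C(=C)CCCC(C)(C)O[Si](CC)(CC)CC.[Cl-] | intermediate (not isolated)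
19 | (2S)-5-[(tert-butyldimethylsilyl)oxy]-2,10-dimethyl-6-methylidene-10-[(triethylsilyl)oxy]-2-[(triethylsilyl)peroxy]undecanal | C[C@@](OO[Si](CC)(CC)CC)(C=O)CCC(O[Si](C)(C)C(C)(C)C)C(=C)CCCC(C)(C)O[Si](CC)(CC)CC | intermediate
20 | (triphenyl-λ5-phosphanylidene)acetaldehyde | O=CC=P(c1ccccc1)(c1ccccc1)c1ccccc1 | starting material
21 | (2E,4S)-7-[(tert-butyldimethylsilyl)oxy]-4,12-dimethyl-8-methylidene-12-[(triethylsilyl)oxy]-4-[(triethylsilyl)peroxy]tridec-2-enal | C[C@@](OO[Si](CC)(CC)CC)(/C=C/C=O)CCC(O[Si](C)(C)C(C)(C)C)C(=C)CCCC(C)(C)O[Si](CC)(CC)CC | intermediate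
22 | (2E,4S)-N,N-dibenzyl-7-[(tert-butyldimethylsilyl)oxy]-4,12-dimethyl-8-methylidene-12-[(triethylsilyl)oxy]-4-[(triethylsilyl)peroxy]tridec-2-en-1-iminium trifluoroacetate | C[C@@](OO[Si](CC)(CC)CC)(/C=C/C=[N+](Cc1ccccc1)Cc1ccccc1)CCC(O[Si](C)(C)C(C)(C)C)C(=C)CCCC(C)(C)O[Si](CC)(CC)CC.[O-]C(=O)C(F)(F)F | intermediate (not isolated)
23 | (4S)-7-[(tert-butyldimethylsilyl)oxy]-4,12-dimethyl-8-methylidene-12-[(triethylsilyl)oxy]-4-[(triethylsilyl)peroxy]tridecanal | C[C@@](OO[Si](CC)(CC)CC)(CCC=O)CCC(O[Si](C)(C)C(C)(C)C)C(=C)CCCC(C)(C)O[Si](CC)(CC)CC | intermediate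
24 | propanoyl chloride | CCC(=O)Cl | starting material
25 | methylketene (prop-1-en-1-one) | CC=C=O | intermediate (not isolated)
26 | (3S,4R)-4-[(3R)-6-[(tert-butyldimethylsilyl)oxy]-3,11-dimethyl-7-methylidene-11-[(triethylsilyl)oxy]-3-[(triethylsilyl)peroxy]dodecyl]-3-methyloxetan-2-one (cis) | C[C@@H]1C(=O)O[C@@H]1CC[C@@](C)(OO[Si](CC)(CC)CC)CCC(O[Si](C)(C)C(C)(C)C)C(=C)CCCC(C)(C)O[Si](CC)(CC)CC | intermediate
27 | (3S,4R)-4-[(3S)-3-hydroperoxy-6,11-dihydroxy-3,11-dimethyl-7-methylidenedodecyl]-3-methyloxetan-2-one | C[C@@H]1C(=O)O[C@@H]1CC[C@@](C)(OO)CCC(O)C(=C)CCCC(C)(C)O | intermediate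
28 | cesium (2S)-2-[(3S,6S)-6-(3,8-dihydroxy-8-methyl-4-methylidenenonyl)-6-methyl-1,2-dioxan-3-yl]propanoate | C=C(CCCC(C)(C)O)C(O)CC[C@@]1(C)CC[C@@H]([C@H](C)C(=O)[O-])OO1.[Cs+] | intermediate (not isolated)
29 | methyl (2S)-2-[(3S,6S)-6-(3,8-dihydroxy-8-methyl-4-methylidenenonyl)-6-methyl-1,2-dioxan-3-yl]propanoate | C=C(CCCC(C)(C)O)C(O)CC[C@@]1(C)CC[C@@H]([C@H](C)C(=O)OC)OO1 | intermediate
30 | aikupikoxide D, methyl (2S)-2-[(3S,6R)-6-(8-hydroxy-8-methyl-4-methylidene-3-oxononyl)-6-methyl-1,2-dioxan-3-yl]propanoate | C=C(CCCC(C)(C)O)C(=O)CC[C@@]1(C)CC[C@@H]([C@H](C)C(=O)OC)OO1 | target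

Total step count: 16. Longest linear sequence: 13 steps (steps 1–3 and 7–16; the branch through steps 4–6 and 7–16 is equally long).

Steps most likely to fail:

1. Step 15 (proposed new method). The peroxide anion may transfer an acyl group between molecules, or the lactone may be hydrolysed or may open by elimination before the 6-exo-tet displacement takes place. The fallback sets out from aldehyde 23. A Wittig reaction with methyl 2-(triphenyl-λ5-phosphanylidene)propanoate would give methyl (2E,6R)-9-[(tert-butyldimethylsilyl)oxy]-2,6,14-trimethyl-10-methylidene-14-[(triethylsilyl)oxy]-6-[(triethylsilyl)peroxy]pentadec-2-enoate F1. HF·pyridine would free methyl (2E,6R)-6-hydroperoxy-9,14-dihydroxy-2,6,14-trimethyl-10-methylidenepentadec-2-enoate F2. Diethylamine in 2,2,2-trifluoroethanol would then close the ring by intramolecular conjugate addition of the hydroperoxide (6-exo-trig), a known way to 1,2-dioxanes with a β-peroxy ester. C2 and C3 would then not be controlled, and the required isomer would have to be separated from its diastereomers. The fallback comes back to the route at 29.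

2. Step 8. The activated epoxide may be intercepted by the silyl ether oxygen on C9 or by the 1,1-disubstituted alkene, that alkene may be epoxidised by peroxo species formed from H3PMo12O40, or partial ionisation may erode the configuration at C6. The fallback sets out from epoxide 15 and moves the perhydrolysis to the four-membered homologue. Ring expansion with dimethylsulfoxonium methylide (Me3S(O)I, KOtBu, t-BuOH, 50 °C) would give tert-butyl(dimethyl)({8-methyl-4-methylidene-1-[(2R)-2-methyloxetan-2-yl]-8-[(triethylsilyl)oxy]nonan-3-yl}oxy)silane F3. Opening with ethereal H2O2 and TMSOTf at −78 °C, a reaction type known to invert tertiary oxetane carbons, would give (3S)-6-[(tert-butyldimethylsilyl)oxy]-3-hydroperoxy-3,11-dimethyl-7-methylidene-11-[(triethylsilyl)oxy]dodecan-1-ol F4, which already carries C4. Silylation (TESCl, imidazole) would give triethyl({(3S)-6-[(tert-butyldimethylsilyl)oxy]-3,11-dimethyl-7-methylidene-11-[(triethylsilyl)oxy]-3-[(triethylsilyl)peroxy]dodecyl}oxy)silane F5, and Swern oxidation would give (3S)-6-[(tert-butyldimethylsilyl)oxy]-3,11-dimethyl-7-methylidene-11-[(triethylsilyl)oxy]-3-[(triethylsilyl)peroxy]dodecanal F6. A Wittig reaction with (methoxymethylidene)triphenyl-λ5-phosphane would give tert-butyl({(4S)-1-methoxy-4,12-dimethyl-8-methylidene-12-[(triethylsilyl)oxy]-4-[(triethylsilyl)peroxy]tridec-1-en-7-yl}oxy)dimethylsilane F7, and hydrolysis of the enol ether with oxalic acid on wet silica gel would lead to aldehyde 23, where the fallback comes back to the route. This version extends by one carbon instead of two and also avoids the α-peroxy aldehyde.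

3. Step 11. The α-silylperoxy aldehyde may fragment by C–C cleavage at the temperature the stabilised ylide needs with a neopentyl-type aldehyde, and the enal formed may be olefinated a second time. The fallback sets out from aldehyde 19. A Peterson olefination with the lithio derivative of N-tert-butyl-2-(trimethylsilyl)ethanimine at −78 °C would give (2E,4S)-N-tert-butyl-7-[(tert-butyldimethylsilyl)oxy]-4,12-dimethyl-8-methylidene-12-[(triethylsilyl)oxy]-4-[(triethylsilyl)peroxy]tridec-2-en-1-imine F8. Aqueous oxalic acid would hydrolyse it to enal 21, where the fallback comes back to the route.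

Further compounds
F1 | step 15 | methyl (2E,6R)-9-[(tert-butyldimethylsilyl)oxy]-2,6,14-trimethyl-10-methylidene-14-[(triethylsilyl)oxy]-6-[(triethylsilyl)peroxy]pentadec-2-enoate | COC(=O)/C(C)=C/CC[C@@](C)(OO[Si](CC)(CC)CC)CCC(O[Si](C)(C)C(C)(C)C)C(=C)CCCC(C)(C)O[Si](CC)(CC)CC
F2 | step 15 | methyl (2E,6R)-6-hydroperoxy-9,14-dihydroxy-2,6,14-trimethyl-10-methylidenepentadec-2-enoate | COC(=O)/C(C)=C/CC[C@@](C)(OO)CCC(O)C(=C)CCCC(C)(C)O
F3 | step 8 | tert-butyl(dimethyl)({8-methyl-4-methylidene-1-[(2R)-2-methyloxetan-2-yl]-8-[(triethylsilyl)oxy]nonan-3-yl}oxy)silane | C[C@]1(CCO1)CCC(O[Si](C)(C)C(C)(C)C)C(=C)CCCC(C)(C)O[Si](CC)(CC)CC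
F4 | step 8 | (3S)-6-[(tert-butyldimethylsilyl)oxy]-3-hydroperoxy-3,11-dimethyl-7-methylidene-11-[(triethylsilyl)oxy]dodecan-1-ol | C[C@@](OO)(CCO)CCC(O[Si](C)(C)C(C)(C)C)C(=C)CCCC(C)(C)O[Si](CC)(CC)CC
F5 | step 8 | triethyl({(3S)-6-[(tert-butyldimethylsilyl)oxy]-3,11-dimethyl-7-methylidene-11-[(triethylsilyl)oxy]-3-[(triethylsilyl)peroxy]dodecyl}oxy)silane | C[C@@](OO[Si](CC)(CC)CC)(CCO[Si](CC)(CC)CC)CCC(O[Si](C)(C)C(C)(C)C)C(=C)CCCC(C)(C)O[Si](CC)(CC)CC
F6 | step 8 | (3S)-6-[(tert-butyldimethylsilyl)oxy]-3,11-dimethyl-7-methylidene-11-[(triethylsilyl)oxy]-3-[(triethylsilyl)peroxy]dodecanal | C[C@@](OO[Si](CC)(CC)CC)(CC=O)CCC(O[Si](C)(C)C(C)(C)C)C(=C)CCCC(C)(C)O[Si](CC)(CC)CC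
F7 | step 8 | tert-butyl({(4S)-1-methoxy-4,12-dimethyl-8-methylidene-12-[(triethylsilyl)oxy]-4-[(triethylsilyl)peroxy]tridec-1-en-7-yl}oxy)dimethylsilane (E/Z mixture) | C[C@@](OO[Si](CC)(CC)CC)(CC=COC)CCC(O[Si](C)(C)C(C)(C)C)C(=C)CCCC(C)(C)O[Si](CC)(CC)CC
F8 | step 11 | (2E,4S)-N-tert-butyl-7-[(tert-butyldimethylsilyl)oxy]-4,12-dimethyl-8-methylidene-12-[(triethylsilyl)oxy]-4-[(triethylsilyl)peroxy]tridec-2-en-1-imine | C[C@@](OO[Si](CC)(CC)CC)(/C=C/C=NC(C)(C)C)CCC(O[Si](C)(C)C(C)(C)C)C(=C)CCCC(C)(C)O[Si](CC)(CC)CC
A1 | direct plan | methyl (2S)-2-[(3S)-6-methoxy-6-methyl-1,2-dioxan-3-yl]propanoate (both epimers at C6) | COC1(C)CC[C@@H]([C@H](C)C(=O)OC)OO1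
A2 | direct plan | methyl (2S)-2-[(3S,6R)-6-methyl-6-(prop-2-en-1-yl)-1,2-dioxan-3-yl]propanoate | C=CC[C@@]1(C)CC[C@@H]([C@H](C)C(=O)OC)OO1
A3 | direct plan | methyl (2S)-2-[(3S,6R)-6-methyl-6-(3-oxopropyl)-1,2-dioxan-3-yl]propanoate | O=CCC[C@@]1(C)CC[C@@H]([C@H](C)C(=O)OC)OO1
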